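**Strategy:** Ring A of the abietane half (C1–C5, C10) is treated as a cyclohexene retron in which the C4 gem-dimethyl carbon lies next to C5 and the C20 methyl sits on C10. A catalytic enantioselective Diels–Alder reaction between an acyclic (E)-1-(arylethyl)-2-methylbutadiene and methacrolein forms C2–C3 and C4–C5 in one operation, sets C5, and places at C4 a formyl group that is later reduced to the second methyl. Cationic arylation then closes ring B. The sesquiterpenoid half is attached as a cyclopropane-fused cyclohexenyl unit; epoxide ring contraction creates the spiro carbon, a benzoin closure the cyclopentanone, and demethylation unveils the quinone methide.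

Key step: step 6

Numbering: abietane numbering C1–C20 for the diterpenoid half; primed numbers C1'–C15' for the sesquiterpenoid half (C4' spiro carbon, C15' ring-ketone carbon, C5'/C1'/C6' cyclopropane, C7' isopropyl-bearing carbon, C10' side-chain ketone).

Assumption: the sense of induction of the chiral catalysts in steps 6 and 11 is assigned from the accepted transition-state models; the antipodal catalyst would be used if a first run showed the opposite sense.

**Step 1**
Reactants: 1 3-bromo-4,5-dimethoxybenzaldehyde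
Product: 2 3,4-dimethoxy-5-(propan-2-yl)benzaldehyde
Conditions: i-PrZnBr, Pd(OAc)2 (2 mol %), CPhos (4 mol %), THF/toluene, rt
Reagents that add atoms: isopropylzinc bromide, CC(C)[Zn]Br
Why: Negishi cross-coupling, in which the CPhos ligand suppresses β-hydride isomerisation so that the secondary alkyl group arrives unrearranged and the organozinc tolerates the aldehyde.

**Step 2**
Reactants: 2 3,4-dimethoxy-5-(propan-2-yl)benzaldehyde
Product: 3 (2E)-3-[3,4-dimethoxy-5-(propan-2-yl)phenyl]prop-2-enal
Conditions: Ph3P=CHCHO, toluene, 80 °C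
Reagents that add atoms: (triphenylphosphoranylidene)acetaldehyde, O=CC=P(c1ccccc1)(c1ccccc1)c1ccccc1
Why: Wittig olefination with a formyl-stabilised ylide, which should give the (E)-enal selectively.

**Step 3**
Reactants: 3 (2E)-3-[3,4-dimethoxy-5-(propan-2-yl)phenyl]prop-2-enal
Product: 4 3-[3,4-dimethoxy-5-(propan-2-yl)phenyl]propanal
Conditions: Hantzsch ester, dibenzylammonium trifluoroacetate (10 mol %), THF, rt
Reagents that add atoms: none
Why: Organocatalytic iminium-type transfer hydrogenation, which reduces only the conjugated C=C bond and leaves the aldehyde.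

**Step 4**
Reactants: 4 3-[3,4-dimethoxy-5-(propan-2-yl)phenyl]propanal
Product: 5 (2E)-5-[3,4-dimethoxy-5-(propan-2-yl)phenyl]-2-methylpent-2-enal
Conditions: Ph3P=C(CH3)CHO, toluene, 100 °C
Reagents that add atoms: 2-(triphenylphosphoranylidene)propanal, CC(C=O)=P(c1ccccc1)(c1ccccc1)c1ccccc1
Why: Wittig olefination with the α-methyl formyl-stabilised ylide, which should give the (E)-trisubstituted enal and thereby fix the diene geometry needed for an s-cis conformer.

**Step 5**
Reactants: 5 (2E)-5-[3,4-dimethoxy-5-(propan-2-yl)phenyl]-2-methylpent-2-enal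
Product: 6 1,2-dimethoxy-5-[(3E)-4-methylhexa-3,5-dien-1-yl]-3-(propan-2-yl)benzene
Conditions: Ph3PCH3Br, KOtBu, THF, 0 °C
Reagents that add atoms: methyltriphenylphosphonium bromide, C[P+](c1ccccc1)(c1ccccc1)c1ccccc1.[Br-]
Why: Wittig methylenation of the enal carbonyl, which completes the (E)-1,2-disubstituted butadiene (C2=C1–C10=C5) without touching the arene.

**Step 6**
Reactants: 6 1,2-dimethoxy-5-[(3E)-4-methylhexa-3,5-dien-1-yl]-3-(propan-2-yl)benzene, 7 methacrolein (2-methylprop-2-enal)
Product: 8 (1S,2R)-2-{2-[3,4-dimethoxy-5-(propan-2-yl)phenyl]ethyl}-1,3-dimethylcyclohex-3-ene-1-carbaldehyde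
Conditions: (S)-3,3-diphenyl-1-(2-methylphenyl)tetrahydro-1H,3H-pyrrolo[1,2-c][1,3,2]oxazaborole·HNTf2 (10 mol %), CH2Cl2, −78 → −40 °C
Reagents that add atoms: none
Why: Concerted, asynchronous [4+2] cycloaddition of the s-cis diene 6 onto methacrolein bound s-trans to the cationic oxazaborolidine, the closest known reaction type being the Corey oxazaborolidinium-catalysed Diels–Alder reaction of 2-substituted acroleins with acyclic dienes. Ring A closes as a six-membered carbocycle in a single intermolecular suprafacial–suprafacial event that forms C2–C3 and C4–C5 together. C5 is set by the catalyst, which exposes one face of the enal, combined with the endo orientation of the formyl group, which places it cis to the arylethyl chain; C4 is a transient stereocentre that is erased when the formyl group becomes the second methyl. The step needs "ortho" regioselectivity (C4 next to C5), secured by the larger HOMO coefficient at the unsubstituted terminus C2 of the 1-alkyl diene pairing with the β-carbon of the activated enal, and high endo selectivity, since the exo adduct would carry the opposite C5 configuration. The (E) geometry at C5=C10 and the C20 methyl on the internal carbon favour the s-cis conformer, and the electron-rich arene is remote from the reacting centres.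

**Step 7**
Reactants: 8 (1S,2R)-2-{2-[3,4-dimethoxy-5-(propan-2-yl)phenyl]ethyl}-1,3-dimethylcyclohex-3-ene-1-carbaldehyde
Product: 10 1,2-dimethoxy-3-(propan-2-yl)-5-{2-[(1S)-2,6,6-trimethylcyclohex-2-en-1-yl]ethyl}benzene, via hydrazone 9 (not isolated)
Conditions: N2H4·H2O, KOH, diethylene glycol, 120 °C then 200 °C
Reagents that add atoms: none
Why: Wolff–Kishner (Huang–Minlon) reduction, which converts the neopentyl formyl group into the second C4 methyl under basic conditions that neither move the trisubstituted alkene nor touch C5.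

**Step 8**
Reactants: 10 1,2-dimethoxy-3-(propan-2-yl)-5-{2-[(1S)-2,6,6-trimethylcyclohex-2-en-1-yl]ethyl}benzene
Product: 11 (5S,10S)-11,12-dimethoxyabieta-8,11,13-triene
Conditions: FSO3H, 2-nitropropane, −78 °C
Reagents that add atoms: none
Why: Cationic Friedel–Crafts cyclialkylation (Bogert–Cook type), in which Markovnikov protonation of C1=C10 gives the C10 cation that is trapped by C9 (ortho to the C11 methoxy group, the other ortho site being flanked by isopropyl) through a chair-like transition state with the C5 side chain equatorial, so that C20 ends axial and trans to H5, the low temperature in a superacid medium letting ring closure outrun deprotonation at C5.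

**Step 9**
Reactants: 11 (5S,10S)-11,12-dimethoxyabieta-8,11,13-triene
Product: 12 (5S,10S)-14-bromo-11,12-dimethoxyabieta-8,11,13-triene
Conditions: NBS, MeCN, 0 °C → rt, dark
Reagents that add atoms: N-bromosuccinimide, O=C1CCC(=O)N1Br
Why: Electrophilic aromatic bromination, which should occur at C14, the only free ring position and para to the C11 methoxy group.

**Step 10**
Reactants: 12 (5S,10S)-14-bromo-11,12-dimethoxyabieta-8,11,13-triene
Product: 13 (5S,10S)-14-bromo-11,12-dimethoxyabieta-8,11,13-trien-7-one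
Conditions: CrO3, AcOH/H2O, rt
Reagents that add atoms: chromium trioxide, O=[Cr](=O)=O
Why: Benzylic oxidation with CrO3, which converts the C7 methylene (para to the C12 methoxy group) into the aryl ketone as in the sugiol series, the tertiary isopropyl C–H being more hindered.

**Step 11**
Reactants: 14 3-methylbutanal, 15 but-3-en-2-one
Product: 16 (2S)-5-oxo-2-(propan-2-yl)hexanal
Conditions: (S)-2-[methoxy(diphenyl)methyl]pyrrolidine (5 mol %), ethyl 3,4-dihydroxybenzoate (20 mol %), neat, 4 °C
Reagents that add atoms: none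
Why: Enamine-catalysed Michael addition (diarylprolinol ether catalysis), in which the (E)-enamine of 14 adds to the enone from the face opposite the diarylmethyl group and so sets C7' as S.

**Step 12**
Reactants: 16 (2S)-5-oxo-2-(propan-2-yl)hexanal
Product: 17 (5S,6E)-7-iodo-5-(propan-2-yl)hept-6-en-2-one
Conditions: CrCl2, CHI3, THF, 0 °C
Reagents that add atoms: iodoform, IC(I)I
Why: Takai olefination, which is aldehyde-selective and (E)-selective, so the methyl ketone and the α-stereocentre are left untouched.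

**Step 13**
Reactants: 17 (5S,6E)-7-iodo-5-(propan-2-yl)hept-6-en-2-one
Product: 18 2-[(3S,4E)-5-iodo-3-(propan-2-yl)pent-4-en-1-yl]-2-methyl-1,3-dioxolane
Conditions: HOCH2CH2OH, pyridinium p-toluenesulfonate (cat.), benzene, reflux (Dean–Stark)
Reagents that add atoms: ethylene glycol, OCCO
Why: Acid-catalysed ketalisation, which protects the C10' ketone for the organolithium steps that follow.

**Step 14**
Reactants: 19 (R)-epichlorohydrin
Product: 21 (2R)-2-(prop-2-en-1-yl)oxirane, via chlorohydrin alkoxide 20 (not isolated)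
Conditions: CH2=CHMgBr, CuI (5 mol %), THF, −40 °C; then aq. NaOH, rt
Reagents that add atoms: vinylmagnesium bromide, C=C[Mg]Br
Why: Copper-catalysed epoxide opening by the Grignard reagent at the unsubstituted terminus followed by base-induced ring closure of the chlorohydrin, which carries the stereocentre of 19 unchanged into 21.

**Step 15**
Reactants: 21 (2R)-2-(prop-2-en-1-yl)oxirane, 18 2-[(3S,4E)-5-iodo-3-(propan-2-yl)pent-4-en-1-yl]-2-methyl-1,3-dioxolane
Product: 23 2-methyl-2-[(3S,4E)-8-[(2R)-oxiran-2-yl]-3-(propan-2-yl)oct-4-en-1-yl]-1,3-dioxolane, via alkylborane 22 (not isolated)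
Conditions: 21, 9-BBN, THF, rt; then 18, PdCl2(dppf) (5 mol %), K3PO4, DMF/H2O, 50 °C
Reagents that add atoms: none
Why: Anti-Markovnikov hydroboration followed by B-alkyl Suzuki–Miyaura coupling, which joins the primary alkylborane to the vinyl iodide with retention of the (E) geometry and leaves the epoxide intact.

**Step 16**
Reactants: 23 2-methyl-2-[(3S,4E)-8-[(2R)-oxiran-2-yl]-3-(propan-2-yl)oct-4-en-1-yl]-1,3-dioxolane
Product: 25 (1S,2R,6S,7S)-7-[(3S)-2-methyl-5-(2-methyl-1,3-dioxolan-2-yl)pentan-3-yl]bicyclo[4.1.0]heptan-2-ol, via lithiated epoxide 24 (not isolated)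
Conditions: lithium 2,2,6,6-tetramethylpiperidide (2.5 equiv), t-BuOMe, 0 °C → rt
Reagents that add atoms: none
Why: Hodgson intramolecular cyclopropanation of an α-lithiated terminal epoxide, in which the trans-lithiated oxirane carbon adds as a carbenoid to the (E)-alkene through a chair-like transition state, so that the oxirane stereocentre (C4') fixes C5', C1' and C6' (hydroxyl trans to the cyclopropane, side chain exo).

**Step 17**
Reactants: 25 (1S,2R,6S,7S)-7-[(3S)-2-methyl-5-(2-methyl-1,3-dioxolan-2-yl)pentan-3-yl]bicyclo[4.1.0]heptan-2-ol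
Product: 26 (1S,6S,7S)-7-[(3S)-2-methyl-5-(2-methyl-1,3-dioxolan-2-yl)pentan-3-yl]bicyclo[4.1.0]heptan-2-one
Conditions: Pr4N[RuO4] (5 mol %), N-methylmorpholine N-oxide, 4 Å MS, CH2Cl2, rt
Reagents that add atoms: none
Why: Ley–Griffith oxidation of the secondary cyclopropyl carbinol, which should give the ketone without ring opening.

**Step 18**
Reactants: 26 (1S,6S,7S)-7-[(3S)-2-methyl-5-(2-methyl-1,3-dioxolan-2-yl)pentan-3-yl]bicyclo[4.1.0]heptan-2-one
Product: 27 2,4,6-triisopropylbenzenesulfonylhydrazone of 26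
Conditions: 2,4,6-(i-Pr)3C6H2SO2NHNH2, THF, rt
Reagents that add atoms: 2,4,6-triisopropylbenzenesulfonohydrazide, CC(C)c1cc(C(C)C)c(S(=O)(=O)NN)c(C(C)C)c1
Why: Hydrazone condensation, which sets up the Shapiro reaction and needs no acid, so the dioxolane survives.

**Step 19**
Reactants: 27 2,4,6-triisopropylbenzenesulfonylhydrazone of 26, 13 (5S,10S)-14-bromo-11,12-dimethoxyabieta-8,11,13-trien-7-one
Product: 30 11,12-dimethoxy-14-(bicyclo[4.1.0]hept-2-en-2-yl)abieta-8,11,13-trien-7-one (C14–C4' bond, C4'=C15' alkene; C5', C1', C6', C7' as in 26), via alkenyllithium 28 (not isolated), via alkenylzinc chloride 29 (not isolated)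
Conditions: 27, n-BuLi (2.2 equiv), THF, −78 → 0 °C; ZnCl2; then 13, Pd2(dba)3 (2.5 mol %), SPhos (10 mol %), THF, 65 °C
Reagents that add atoms: none
Why: Shapiro reaction (deprotonation at C15', the only accessible α-position, then loss of sulfinate and N2) followed by transmetallation to zinc and Negishi coupling with the hindered aryl bromide, the organozinc tolerating the C7 ketone.

**Step 20**
Reactants: 30 11,12-dimethoxy-14-(bicyclo[4.1.0]hept-2-en-2-yl)abieta-8,11,13-trien-7-one
Product: 31 4',15'-epoxide of 30 with the oxygen anti to the cyclopropane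
Conditions: mCPBA, NaHCO3, CH2Cl2, 0 °C
Reagents that add atoms: 3-chloroperoxybenzoic acid, OOC(=O)c1cccc(Cl)c1
Why: Prilezhaev epoxidation, which should deliver oxygen to the alkene face anti to the fused cyclopropane (as for 2-carene) and thereby set C4' and C15', while the aryl ketone resists Baeyer–Villiger oxidation under buffered conditions.

**Step 21**
Reactants: 31 4',15'-epoxide of 30
Product: 32 11,12-dimethoxy-14-(2-formylbicyclo[3.1.0]hexan-2-yl)abieta-8,11,13-trien-7-one (C4' quaternary: aryl syn and formyl C15' anti to the cyclopropane)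
Conditions: MeAl(OAr)2 [Ar = 4-bromo-2,6-di-tert-butylphenyl] (2.2 equiv), CH2Cl2, −78 °C
Reagents that add atoms: none
Why: Meinwald rearrangement with ring contraction, in which ionisation of the C4'–O bond (tertiary, benzylic and cyclopropylcarbinyl) is followed by 1,2-shift of the ring bond C15'–C3' to C4' on the face opposite the departing oxygen, so that the aryl group ends syn and the new formyl group anti to the cyclopropane, while the bulky aluminium Lewis acid in excess ties up the C7 ketone and favours alkyl over hydride shift.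

**Step 22**
Reactants: 32 11,12-dimethoxy-14-(2-formylbicyclo[3.1.0]hexan-2-yl)abieta-8,11,13-trien-7-one
Product: 33 spiro α-ketol (C7–C15' bond; C7–OH, C15'=O; catechol dimethyl ether; C10' dioxolane; C7 configuration immaterial)
Conditions: 2-mesityl-6,7-dihydro-5H-pyrrolo[2,1-c][1,2,4]triazol-2-ium chloride (20 mol %), DBU (20 mol %), toluene, 60 °C
Reagents that add atoms: none
Why: Intramolecular crossed benzoin reaction, in which the Breslow intermediate of the non-enolisable aldehyde adds to the nearby C7 aryl ketone and closes the five-membered ring, the new C7 carbinol centre being destroyed in the next step.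

**Step 23**
Reactants: 33 spiro α-ketol
Product: 34 CNP0140364.1 (target)
Conditions: BBr3 (6 equiv), CH2Cl2, −78 → 0 °C; then 1 M HCl/THF, rt
Reagents that add atoms: water, O
Why: Lewis-acid ether cleavage with benzylic dehydration, in which BBr3 removes both aryl methyl groups and ionises the tertiary para-hydroxybenzylic C7–OH so that the catechol loses water to the hydroxy-para-quinone methide (C7=C8, C12=O, C11–OH), and the acidic work-up hydrolyses the dioxolane to the C10' ketone.

**Compound list**

1 | 3-bromo-4,5-dimethoxybenzaldehyde | COc1cc(C=O)cc(Br)c1OC | starting material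
2 | 3,4-dimethoxy-5-(propan-2-yl)benzaldehyde | COc1cc(C=O)cc(C(C)C)c1OC | intermediate
3 | (2E)-3-[3,4-dimethoxy-5-(propan-2-yl)phenyl]prop-2-enal | COc1cc(/C=C/C=O)cc(C(C)C)c1OC | intermediate
4 | 3-[3,4-dimethoxy-5-(propan-2-yl)phenyl]propanal | COc1cc(CCC=O)cc(C(C)C)c1OC | intermediate
5 | (2E)-5-[3,4-dimethoxy-5-(propan-2-yl)phenyl]-2-methylpent-2-enal | COc1cc(CC/C=C(\C)C=O)cc(C(C)C)c1OC | intermediate
6 | 1,2-dimethoxy-5-[(3E)-4-methylhexa-3,5-dien-1-yl]-3-(propan-2-yl)benzene | COc1cc(CC/C=C(\C)C=C)cc(C(C)C)c1OC | intermediate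
7 | methacrolein | CC(=C)C=O | starting material
8 | (1S,2R)-2-{2-[3,4-dimethoxy-5-(propan-2-yl)phenyl]ethyl}-1,3-dimethylcyclohex-3-ene-1-carbaldehyde | COc1cc(CC[C@@H]2C(C)=CCC[C@]2(C)C=O)cc(C(C)C)c1OC | intermediate
9 | hydrazone of 8 | COc1cc(CC[C@@H]2C(C)=CCC[C@]2(C)C=NN)cc(C(C)C)c1OC | intermediate
10 | 1,2-dimethoxy-3-(propan-2-yl)-5-{2-[(1S)-2,6,6-trimethylcyclohex-2-en-1-yl]ethyl}benzene | COc1cc(CC[C@@H]2C(C)=CCCC2(C)C)cc(C(C)C)c1OC | intermediate
11 | (5S,10S)-11,12-dimethoxyabieta-8,11,13-triene | COc1c(OC)c(C(C)C)cc2c1[C@@]1(C)CCCC(C)(C)[C@@H]1CC2 | intermediate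
12 | (5S,10S)-14-bromo-11,12-dimethoxyabieta-8,11,13-triene | COc1c(OC)c(C(C)C)c(Br)c2c1[C@@]1(C)CCCC(C)(C)[C@@H]1CC2 | intermediate
13 | (5S,10S)-14-bromo-11,12-dimethoxyabieta-8,11,13-trien-7-one | COc1c(OC)c(C(C)C)c(Br)c2c1[C@@]1(C)CCCC(C)(C)[C@@H]1CC2=O | intermediate
14 | 3-methylbutanal | CC(C)CC=O | starting material
15 | but-3-en-2-one | CC(=O)C=C | starting material
16 | (2S)-5-oxo-2-(propan-2-yl)hexanal | CC(=O)CC[C@@H](C(C)C)C=O | intermediate
17 | (5S,6E)-7-iodo-5-(propan-2-yl)hept-6-en-2-one | CC(=O)CC[C@@H](C(C)C)/C=C/I | intermediate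
18 | 2-[(3S,4E)-5-iodo-3-(propan-2-yl)pent-4-en-1-yl]-2-methyl-1,3-dioxolane | CC1(CC[C@@H](C(C)C)/C=C/I)OCCO1 | intermediate
19 | (R)-epichlorohydrin | ClC[C@H]1CO1 | starting material
20 | (2R)-1-chloropent-4-en-2-ol (formed as its magnesium alkoxide) | ClC[C@H](O)CC=C | intermediate
21 | (2R)-2-(prop-2-en-1-yl)oxirane | C=CC[C@@H]1CO1 | intermediate
22 | 9-{3-[(2R)-oxiran-2-yl]propyl}-9-borabicyclo[3.3.1]nonane | B1(CCC[C@@H]2CO2)C3CCCC1CCC3 | intermediate
23 | 2-methyl-2-[(3S,4E)-8-[(2R)-oxiran-2-yl]-3-(propan-2-yl)oct-4-en-1-yl]-1,3-dioxolane | CC1(CC[C@@H](C(C)C)/C=C/CCC[C@@H]2CO2)OCCO1 | intermediate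
24 | trans-α-lithiated epoxide of 23 | CC1(CC[C@@H](C(C)C)/C=C/CCC[C@@H]2[C@@H]([Li])O2)OCCO1 | intermediate
25 | (1S,2R,6S,7S)-7-[(3S)-2-methyl-5-(2-methyl-1,3-dioxolan-2-yl)pentan-3-yl]bicyclo[4.1.0]heptan-2-ol | CC1(OCCO1)CC[C@@H](C(C)C)[C@H]2[C@@H]3CCC[C@@H](O)[C@@H]32 | intermediate
26 | (1S,6S,7S)-7-[(3S)-2-methyl-5-(2-methyl-1,3-dioxolan-2-yl)pentan-3-yl]bicyclo[4.1.0]heptan-2-one | CC1(OCCO1)CC[C@@H](C(C)C)[C@H]2[C@@H]3CCCC(=O)[C@@H]32 | intermediate
27 | 2,4,6-triisopropylbenzenesulfonylhydrazone of 26 | CC1(OCCO1)CC[C@@H](C(C)C)[C@H]2[C@@H]3CCCC(=NNS(=O)(=O)c4c(C(C)C)cc(C(C)C)cc4C(C)C)[C@@H]32 | intermediate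
28 | alkenyllithium (Li on C4', C4'=C15') | CC1(OCCO1)CC[C@@H](C(C)C)[C@H]2[C@@H]3CCC=C([Li])[C@@H]32 | intermediate
29 | alkenylzinc chloride (ZnCl on C4') | CC1(OCCO1)CC[C@@H](C(C)C)[C@H]2[C@@H]3CCC=C([Zn]Cl)[C@@H]32 | intermediate
30 | 11,12-dimethoxy-14-(cyclopropane-fused cyclohexenyl)abieta-8,11,13-trien-7-one (C14–C4', C4'=C15') | COc1c(OC)c(C(C)C)c(C3=CCC[C@H]4[C@H]([C@@H](CCC5(C)OCCO5)C(C)C)[C@@H]34)c2c1[C@@]1(C)CCCC(C)(C)[C@@H]1CC2=O | intermediate
31 | 4',15'-epoxide of 30, oxygen anti to the cyclopropane | COc1c(OC)c(C(C)C)c([C@]36O[C@@H]6CC[C@H]4[C@H]([C@@H](CCC5(C)OCCO5)C(C)C)[C@@H]34)c2c1[C@@]1(C)CCCC(C)(C)[C@@H]1CC2=O | intermediate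
32 | ring-contracted aldehyde (C4' quaternary, aryl syn and CHO anti to the cyclopropane) | COc1c(OC)c(C(C)C)c([C@@]3(C=O)CC[C@H]4[C@H]([C@@H](CCC5(C)OCCO5)C(C)C)[C@@H]34)c2c1[C@@]1(C)CCCC(C)(C)[C@@H]1CC2=O | intermediate
33 | spiro α-ketol (C7–OH, C15'=O, catechol dimethyl ether, C10' dioxolane; C7 either configuration) | CC6(OCCO6)CC[C@@H](C(C)C)[C@H]1[C@@H]2CC[C@@]3(C(=O)C4(O)c5c3c(C(C)C)c(OC)c(OC)c5[C@@]3(C)CCCC(C)(C)[C@@H]3C4)[C@@H]21 | intermediate
34 | CNP0140364.1 | CC(=O)CC[C@@H](C(C)C)[C@H]1[C@@H]2CC[C@@]3(C(=O)C4=C5C3=C(C(C)C)C(=O)C(O)=C5[C@@]3(C)CCCC(C)(C)[C@@H]3C4)[C@@H]21 | target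

**Totals:** 23 steps; longest linear sequence 15 steps (steps 1–10, then 19–23).

**Steps most likely to fail**

Step 21. A competing 1,2-hydride shift from C15', or capture of the developing C4' cation by the C7 carbonyl oxygen, could divert the rearrangement. The fallback moves the ring contraction to a tetrasubstituted epoxide that has neither a migrating hydrogen nor a free ketone. It sets out from 30. NaBH4 would reduce the C7 ketone to the benzylic alcohol F4. Catalytic TfOH would ionise it, and the ortho-alkenylbenzyl cation would close by 4π electrocyclisation and loss of the C15' proton to the fused indene F5 (new C7–C15' bond, C4'=C15' alkene). mCPBA epoxidation anti to the cyclopropane would give the epoxide F6. BF3·OEt2 would then induce the same anti 1,2-shift of C3' to the spiro 2-indanone F7 (C7–H). BBr3 followed by acidic work-up would give the catechol ketone F8. Ag2O would oxidise it to the ortho-quinone F9, which tautomerises (C7–H to O11) and so comes back to the route at 34.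

Step 6. Incomplete regiocontrol, exo approach or insufficient facial discrimination by the catalyst would erode the C5 configuration. The fallback uses auxiliary control and sets out from 6. A TiCl4-promoted Diels–Alder reaction with the methacrylate ester of (R)-pantolactone (or its antipode, as the sense of induction requires) would give the ester adduct F1. LiAlH4 would cleave the auxiliary and give the neopentyl alcohol F2. MsCl/Et3N would give the mesylate F3, and LiEt3BH would reduce it to the gem-dimethyl compound, coming back to the route at 10.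

Step 22. Slow formation of the Breslow intermediate from the α-quaternary aldehyde, or retro-benzoin, could stall the closure. The fallback is a reductive closure that sets out from 32. SmI2 (THF, −78 °C) would effect ketyl–carbonyl pinacol coupling to the cis-diol F10, and oxidation of its secondary C15' hydroxyl (Pr4N[RuO4], N-methylmorpholine N-oxide) would come back to the route at 33.

**Further compounds**

F1 | step 6 | (R)-pantolactone ester analogue of 8 | COc1cc(CC[C@@H]2C(C)=CCC[C@]2(C)C(=O)O[C@H]3C(=O)OCC3(C)C)cc(C(C)C)c1OC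
F2 | step 6 | neopentyl alcohol from F1 | COc1cc(CC[C@@H]2C(C)=CCC[C@]2(C)CO)cc(C(C)C)c1OC
F3 | step 6 | mesylate of F2 | COc1cc(CC[C@@H]2C(C)=CCC[C@]2(C)COS(C)(=O)=O)cc(C(C)C)c1OC
F4 | step 21 | C7 benzylic alcohol from 30 (C7 either configuration) | COc1c(OC)c(C(C)C)c(C3=CCC[C@H]4[C@H]([C@@H](CCC5(C)OCCO5)C(C)C)[C@@H]34)c2c1[C@@]1(C)CCCC(C)(C)[C@@H]1CC2O
F5 | step 21 | fused indene (C7–C15' bond, C4'=C15') | COc1c(OC)c(C(C)C)c3c2c1[C@@]1(C)CCCC(C)(C)[C@@H]1CC2C4=C3[C@@H]5[C@@H]([C@@H](CCC6(C)OCCO6)C(C)C)[C@@H]5CC4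
F6 | step 21 | 4',15'-epoxide of F5, oxygen anti to the cyclopropane | COc1c(OC)c(C(C)C)c3c2c1[C@@]1(C)CCCC(C)(C)[C@@H]1CC2[C@@]47O[C@]37[C@@H]5[C@@H]([C@@H](CCC6(C)OCCO6)C(C)C)[C@@H]5CC4
F7 | step 21 | spiro 2-indanone with C7–H (dimethyl ether, dioxolane) | CC6(OCCO6)CC[C@@H](C(C)C)[C@H]1[C@@H]2CC[C@@]3(C(=O)C4c5c3c(C(C)C)c(OC)c(OC)c5[C@@]3(C)CCCC(C)(C)[C@@H]3C4)[C@@H]21
F8 | step 21 | catechol diketone | CC(=O)CC[C@@H](C(C)C)[C@H]1[C@@H]2CC[C@@]3(C(=O)C4c5c3c(C(C)C)c(O)c(O)c5[C@@]3(C)CCCC(C)(C)[C@@H]3C4)[C@@H]21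
F9 | step 21 | ortho-quinone tautomer of 34 | CC(=O)CC[C@@H](C(C)C)[C@H]1[C@@H]2CC[C@@]3(C(=O)C4C5=C(C(=O)C(=O)C(C(C)C)=C35)[C@@]6(C)CCCC(C)(C)[C@@H]6C4)[C@@H]21
F10 | step 22 | C7,C15' cis-diol | CC6(OCCO6)CC[C@@H](C(C)C)[C@H]1[C@@H]2CC[C@@]3(C(O)C4(O)c5c3c(C(C)C)c(OC)c(OC)c5[C@@]3(C)CCCC(C)(C)[C@@H]3C4)[C@@H]21
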